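## Analysis of the target

CNP0294555.0 is a decameric phlorotannin: ten benzene rings, each a phloroglucinol unit, joined by six diaryl ether bonds and three biaryl bonds, with 24 free phenolic hydroxyls and no other functional group. Rings A to D form an ether chain: ring A (3,5-dihydroxyphenyl) sits on the C1 oxygen of ring B, ring B carries ring C on its C2 oxygen, and ring C (oxygens at C1, C2, C4, C6) is joined through its C4 oxygen to the C1 oxygen of ring D. Three identical biaryl arms hang from this chain, two on the C2 and C6 oxygens of ring D (rings E–F) and one on the C6 oxygen of ring B (rings E'–F'). Each ring E is bound through its C1 oxygen, has hydroxyls at C2, C4 and C6, a hydrogen at C3 and the 2,4,6-trihydroxyphenyl ring F at C5. There is no stereocentre, and the E–F axes are not stereogenic because ring F is symmetric about the axis. The free polyphenol is easily oxidised by air, so the skeleton must be carried as alkyl ethers and uncovered in the last step. The difficulty is crowding: rings B and D each bear three contiguous aryloxy groups, every ring E oxygen at C1 lies between two oxygenated carbons, and each E–F bond is a tetra-ortho-oxygenated biaryl bond. The strategy rests on the pattern of ring E: E-C6, E-C1, E-C2 and E-C3 (C–OH, C–OAr, C–OR, C–H) map onto the four carbons of a 4-aryloxy-3-alkoxycyclobutenone, and E-C4 and E-C5 (C–OR, C–aryl) onto an aryl ynol ether, so the crowded ether and the crowded biaryl are both in place before the ring exists.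

## Retrosynthetic reasoning

**47 from 46.** The last operation removes all 24 O-alkyl groups at once. 46 carries only methyl and ethyl ethers, so a boron trihalide, which cuts O–alkyl and not O–aryl bonds, can do this in one step.

**46 from 24 and 45.** The bond cut joins the oxygen on ring D C1 to ring C C4. It divides the decamer into two pentamers, and it is the only ether of the A–B–C–D chain whose aryl carbon has two ortho hydrogens. Ring C can therefore be the electrophile, and the crowded ring D hydroxyl between two aryloxy groups only has to act as nucleophile. Forward, this is a copper-catalysed arylation of phenol 24 by aryl iodide 45. A diaryliodonium salt of 45 would transfer the aryl group more easily, but oxidising the iodide to trivalent iodine in a molecule with five alkoxy-rich rings would not be selective.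

**24 from 22 through 23.** The ring D C1 oxygen is held as a benzyl ether through the annulation. The two hydroxyls that the annulation leaves on the rings E are methylated first (23), so that hydrogenolysis frees only the ring D C1 hydroxyl.

**22 from 18 and 6 (key disconnection).** In each ring E three bonds are cut: E-C5–C6, E-C3–C4 and E-C1–C6. This leaves E-C6, C1, C2 and C3 as a cyclobutenone already attached to the ring D oxygen, and E-C4 and C5 as the ynol ether that carries ring F. Neither the crowded aryl ether nor the tetra-ortho-oxygenated biaryl then has to be made by coupling: the first is an alkyl ether in 18, the second forms when a ketene carbon bonds to the alkyne carbon that bears ring F. Forward, one thermal cascade run in two directions, with two molecules of 6, must close both rings E.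

**18 from 14 and 15.** Each cyclobutenone is cut into an aryloxyketene and one molecule of the alkyne 15, a (2+2) cycloaddition, so the bis-cyclobutenone takes up two molecules of 15. The ketenes come from the diacid 14 through its acid chloride, so the ring D to ring E oxygens enter as simple aryloxyacetic acids.

**14 from 7 and 9 through 8, 10, 12 and 13.** Ring D is the trihydroxybenzaldehyde 7. Its most acidic 4-hydroxyl takes the benzyl group (8), the two flanking hydroxyls take the acetate arms from 9 (10), and the formyl group becomes the ring D C4 oxygen by aryl migration to oxygen (12), which is methylated (13) before hydrolysis to 14.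

**6 from 2 and 3; 2 from 1.** The aryl–alkyne bond is cut, giving the iodide 2 of the symmetric arene 1 and a methoxyethynyl metal made from acetal 3.

**45 from 40 and 6 through 44; 40 from 37 and 15.** The third arm is disconnected the same way, on one cyclobutenone. The aryl iodide on ring C is inert to the thermal cascade.

**37 from 34 and 35 through 36.** The ring A to ring B ether is cut at the ring A carbon, which has no ortho substituent. An oxidative copper coupling of the boronic acid 35 with the ring B C1 hydroxyl leaves the aryl iodide untouched.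

**34 from 27, 26 and 31 through 28, 30 and 32; 26 from 25.** Ring B is the difluoroaldehyde 27. Its formyl group activates both fluorides for substitution, first by the hindered ring C phenoxide 26 (the tri-ortho-substituted B–C ether) and then by an oxygen nucleophile, which is alkylated with 31. The formyl group then turns into the ring B C1 oxygen by aryl migration.

## Alternatives that were turned down

**Alternative 1:** The two ethers on ring D C2 and C6 are cut with ring D at the quinone oxidation level. Forward, two equivalents of the preformed biaryl phenol A2 displace both chlorides of the dichloroquinone A3 under carbonate base in a polar solvent, giving the bis(aryloxy)quinone A1 without closing a ring.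
- For: addition–elimination of phenoxides on haloquinones is old, metal-free chemistry, two bonds form at once, and reduction of A1 gives ring D with its hindered and unhindered hydroxyls already differentiated. On precedent for the bond-forming event it is stronger than the chosen route.
- Against: A2 must already contain the tetra-ortho-oxygenated E–F bond, so the hardest C–C bond is moved into a starting material that needs a hindered biaryl coupling or an oxidative dimerisation and desymmetrisation. An electron-rich, hindered phenoxide and an oxidising quinone invite electron transfer and attack through carbon. The third arm on ring B needs a separate solution.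
- Comparison: the chosen route offers, in place of that precedent, both crowded bonds of each arm made without any coupling, and rings F from the cheap arene 1. Its own reliable ether-forming steps (steps 13 and 14) use the same addition–elimination idea on 27, where no redox partner is present.

**Alternative 2:** Ring F is cut at F-C2–C3 and F-C5–C6 and grown onto ring E. Forward, an alkoxide-mediated double Claisen condensation of the arylmalonate A5 with the oxopentanedioate A6 closes ring F as its 3,5-diester A4.
- For: it is polyketide-like, uses very cheap three- and five-carbon pieces, and replaces the hindered biaryl bond by an aryl–malonate bond. On cost of the ring F carbons it is at least as good as the chosen route.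
- Against: A5 requires C-arylation of a malonate at a ring E carbon flanked by two methoxy groups. A4 carries two ester groups that must be hydrolysed and decarboxylated and three hydroxyls that must be protected. It builds one ring per run and does nothing for the six ethers: the ring E C1 oxygen, a benzyl ether in A4, must later be joined three times to rings D and B through a phenol flanked by two methoxy groups.
- Comparison: it needs about four steps per ring F where the chosen route needs none, and it leaves the crowded ethers, which the chosen key step settles, to late couplings.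

**Alternative 3:** Ring A is cut at A-C1–C6 and A-C4–C5 and built on the ring B C1 oxygen. Forward, the 6-aryloxy-4-methoxy-2-pyranone A8 and the ketene acetal A9 undergo (4+2) cycloaddition, decarboxylation and loss of an alcohol to give the pentamer A7.
- For: the ether between two aryloxy groups on ring B is made without arylating a hindered phenol, the regiochemistry is unambiguous, gas loss makes the aromatisation irreversible, and the 3,5-dioxygenation comes out directly. In avoiding a metal-mediated ether coupling it follows the same logic as the chosen route.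
- Against: it spends the key step on the easiest ring. Ring A has no ortho substituent and is attached in one step with 35 (step 17). A8 can only be made from the complete B–C–E'–F' phenol, so every hard bond must exist beforehand. A pyranone with donor oxygens at C4 and C6 is a poor diene for an electron-rich alkene, and its aryloxy group is a leaving group on a vinylogous carbonate.
- Comparison: the chosen route applies the "ring built on a buried oxygen" idea where the crowding is, at the three rings E, and forms the biaryl bond in the same step.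

Key step: step 9

**Remarks on the chemistry (assumptions)**
- The ynol ether is carried as its methyl ether 6. An ethyl ynol ether would fragment by a retro-ene reaction in the temperature range of the cyclobutenone opening; the alkyl group is removed in the last step either way.
- The fragment that arylates ring D must already hold the third arm (rings E' and F') on ring B, so it is the pentamer 45.
- The target has no stereogenic element. Cyclobutenones 18 and 40 are used as stereoisomer mixtures, since their sp3 centres are lost on annulation.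
- Steps 4, 8 and 9 run in two directions: the doubly functional ring D compound takes up two molecules of its partner (9, 15 and 6 respectively), one per arm.

## Route

Step 1
Reactants: 1 1,3,5-trimethoxybenzene
Product: 2 2-iodo-1,3,5-trimethoxybenzene
Conditions: NIS (1.0 equiv), MeCN, rt
Reagents that add atoms: N-iodosuccinimide, O=C1CCC(=O)N1I
Why: Electrophilic aromatic iodination; the three free positions of 1 are equivalent and one equivalent of reagent should stop at the monoiodide.

Step 2
Reactants: 3 2-chloro-1,1-dimethoxyethane (chloroacetaldehyde dimethyl acetal); 2 2-iodo-1,3,5-trimethoxybenzene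
Product: 6 2-(methoxyethynyl)-1,3,5-trimethoxybenzene, via lithium methoxyacetylide 4 (not isolated), via (methoxyethynyl)zinc chloride 5 (not isolated)
Conditions: 3, LiNEt2 (from Et2NH and n-BuLi, 3.2 equiv), THF, 0 °C; ZnCl2; then 2, Pd(PPh3)4 (5 mol%), THF, 50 °C; neutral work-up, basic alumina
Reagents that add atoms: none
Why: Two base-induced eliminations and a deprotonation turn 3 into the alkoxyacetylide; transmetalation to zinc and Negishi coupling with the aryl iodide should give the aryl ynol ether. Oxidative addition of an aryl iodide is easy even between two methoxy groups, and the alkynylzinc is small.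

Step 3
Reactants: 7 3,4,5-trihydroxybenzaldehyde
Product: 8 4-(benzyloxy)-3,5-dihydroxybenzaldehyde
Conditions: BnBr (1.0 equiv), NaHCO3, NaI (cat.), DMF, 40 °C
Reagents that add atoms: benzyl bromide, BrCc1ccccc1
Why: Williamson alkylation; the 4-hydroxyl is para to the formyl group and the most acidic, so a hydrogencarbonate base and one equivalent of halide should alkylate it alone.

Step 4
Reactants: 8 4-(benzyloxy)-3,5-dihydroxybenzaldehyde; 9 methyl bromoacetate
Product: 10 dimethyl 2,2'-{[2-(benzyloxy)-5-formyl-1,3-phenylene]bis(oxy)}diacetate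
Conditions: 9 (2.4 equiv), K2CO3, acetone, reflux
Reagents that add atoms: none
Why: Williamson alkylation of both remaining phenols; the two O–CH2 bonds formed here become the crowded ring D to ring E ethers.

Step 5
Reactants: 10 dimethyl 2,2'-{[2-(benzyloxy)-5-formyl-1,3-phenylene]bis(oxy)}diacetate
Product: 12 dimethyl 2,2'-{[2-(benzyloxy)-5-hydroxy-1,3-phenylene]bis(oxy)}diacetate, via aryl formate 11 (not isolated)
Conditions: mCPBA, CH2Cl2, 0 °C to rt; then K2CO3 (cat.), MeOH, rt
Reagents that add atoms: 3-chloroperoxybenzoic acid, OOC(=O)c1cccc(Cl)c1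
Why: Baeyer–Villiger oxidation; the trioxygenated aryl group migrates to oxygen, and brief methanolysis cleaves the aryl formate while the methyl esters only exchange with the solvent.

Step 6
Reactants: 12 dimethyl 2,2'-{[2-(benzyloxy)-5-hydroxy-1,3-phenylene]bis(oxy)}diacetate
Product: 13 dimethyl 2,2'-{[2-(benzyloxy)-5-methoxy-1,3-phenylene]bis(oxy)}diacetate
Conditions: MeI, K2CO3, acetone, reflux
Reagents that add atoms: iodomethane, CI
Why: Williamson methylation of the only free phenol fixes the ring D C4 oxygen as a methyl ether.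

Step 7
Reactants: 13 dimethyl 2,2'-{[2-(benzyloxy)-5-methoxy-1,3-phenylene]bis(oxy)}diacetate
Product: 14 2,2'-{[2-(benzyloxy)-5-methoxy-1,3-phenylene]bis(oxy)}diacetic acid
Conditions: LiOH, THF/H2O, rt; then aq. HCl
Reagents that add atoms: lithium hydroxide, [Li+].[OH-]
Why: Saponification of both methyl esters; benzyl and methyl ethers are inert.

Step 8
Reactants: 14 2,2'-{[2-(benzyloxy)-5-methoxy-1,3-phenylene]bis(oxy)}diacetic acid; 15 ethoxyethyne (2 equiv)
Product: 18 4,4'-{[2-(benzyloxy)-5-methoxy-1,3-phenylene]bis(oxy)}bis(3-ethoxycyclobut-2-en-1-one) as a mixture of diastereomers, via diacid chloride 16 (not isolated), via bis(aryloxyketene) 17 (not isolated)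
Conditions: 1-chloro-N,N,2-trimethylprop-1-en-1-amine (2.05 equiv), CH2Cl2, 0 °C to rt; 15 (6 equiv), Et3N (2.2 equiv, slow addition), Et2O, 0 °C to rt
Reagents that add atoms: ethoxyethyne (second equivalent for the second arm), CCOC#C
Why: The neutral chloro-enamine makes the acid chloride without a Vilsmeier-type electrophile that could attack ring D. Dehydrochlorination gives the two aryloxyketenes, each of which adds one molecule of 15 by (2+2) cycloaddition, ketene carbonyl carbon to the unsubstituted alkyne carbon, the known ketene–ethoxyethyne route to 3-ethoxycyclobutenones. The two sp3 centres form without control and are lost in step 9.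

Step 9
Reactants: 18 4,4'-{[2-(benzyloxy)-5-methoxy-1,3-phenylene]bis(oxy)}bis(3-ethoxycyclobut-2-en-1-one); 6 2-(methoxyethynyl)-1,3,5-trimethoxybenzene
Product: 22 6,6'-{[2-(benzyloxy)-5-methoxy-1,3-phenylene]bis(oxy)}bis[5-ethoxy-3-methoxy-2-(2,4,6-trimethoxyphenyl)phenol], via bis(vinylketene) 19 (not isolated), via bis(4-vinylcyclobutenone) 20 (not isolated), via bis(dienylketene) 21 (not isolated)
Conditions: 6 (3 equiv), degassed toluene, 110 °C, sealed vessel; then K2CO3, MeOH, rt
Reagents that add atoms: none
Why: Each cyclobutenone of 18 opens by a thermal conrotatory 4π electrocyclic reaction, the aryloxy group turning outward, to a vinylketene (19). The ketene adds 6 by (2+2) cycloaddition, its carbonyl carbon bonding to the aryl-bearing, nucleophilic alkyne carbon (E-C5–C6) and its α-carbon to the methoxy-bearing carbon (E-C3–C4), to give the 4-vinylcyclobutenone 20. 20 opens again (4π) to the dienylketene 21, and each ring E closes by a 6π disrotatory electrocyclisation between the ketene carbon and the aryloxy-bearing terminus (E-C1–C6), followed by tautomerisation of the cyclohexadienone to the phenol. The closest known reaction is the Danheiser benzannulation of cyclobutenones with alkoxy- and siloxyalkynes; a 4-aryloxy-3-alkoxycyclobutenone, an aryl ynol ether this hindered and a two-fold version have not been tried, and this is where the risk of the route sits. No stereocentre is formed: the two sp3 carbons of 18 become aromatic and the E–F axes are not stereogenic. The step needs one regiochemistry in the (2+2) event, ring F between the new hydroxyl and the methoxy carbon, and the polarisation of the ynol ether (positive charge stabilised on the oxygen-bearing carbon) enforces it; a dienylketene of the wrong geometry can only revert, since both ring openings are reversible. Excess 6 keeps the vinylketenes from dimerising, and the methanolysis at the end releases any product phenol that a ketene has acylated.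

Step 10
Reactants: 22 6,6'-{[2-(benzyloxy)-5-methoxy-1,3-phenylene]bis(oxy)}bis[5-ethoxy-3-methoxy-2-(2,4,6-trimethoxyphenyl)phenol]
Product: 23 2-(benzyloxy)-1,3-bis[6-ethoxy-2,4-dimethoxy-3-(2,4,6-trimethoxyphenyl)phenoxy]-5-methoxybenzene
Conditions: MeI, K2CO3, DMF, 50 °C
Reagents that add atoms: iodomethane, CI
Why: Williamson methylation of the two new, hindered phenols; a small electrophile in a polar solvent should reach them.

Step 11
Reactants: 23 2-(benzyloxy)-1,3-bis[6-ethoxy-2,4-dimethoxy-3-(2,4,6-trimethoxyphenyl)phenoxy]-5-methoxybenzene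
Product: 24 2,6-bis[6-ethoxy-2,4-dimethoxy-3-(2,4,6-trimethoxyphenyl)phenoxy]-4-methoxyphenol
Conditions: H2 (1 atm), Pd/C, EtOAc/MeOH, rt
Reagents that add atoms: none
Why: Hydrogenolysis of the benzyl ether; nothing else in 23 is reducible, and only the ring D C1 hydroxyl is freed.

Step 12
Reactants: 25 2,6-dimethoxyphenol
Product: 26 4-iodo-2,6-dimethoxyphenol
Conditions: I2, NaHCO3, THF/H2O, 0 °C
Reagents that add atoms: iodine, II
Why: Electrophilic iodination of the phenoxide, which directs to the only free ortho or para position, C4.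

Step 13
Reactants: 27 2,6-difluoro-4-methoxybenzaldehyde; 26 4-iodo-2,6-dimethoxyphenol
Product: 28 2-fluoro-6-(4-iodo-2,6-dimethoxyphenoxy)-4-methoxybenzaldehyde
Conditions: K2CO3, DMF, 80 °C
Reagents that add atoms: none
Why: Nucleophilic aromatic substitution; both fluorides are ortho to the formyl group, and the electrophilic carbon is unhindered, so the phenoxide flanked by two methoxy groups can form the tri-ortho-substituted B–C ether. The first aryloxy group deactivates the ring, so the reaction should stop at monosubstitution.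

Step 14
Reactants: 28 2-fluoro-6-(4-iodo-2,6-dimethoxyphenoxy)-4-methoxybenzaldehyde
Product: 30 2-hydroxy-6-(4-iodo-2,6-dimethoxyphenoxy)-4-methoxybenzaldehyde, via sulfonylethyl ether 29 (not isolated)
Conditions: MeSO2CH2CH2OH, NaH, DMF, 0 °C to rt; then aq. HCl
Reagents that add atoms: 2-(methylsulfonyl)ethanol, CS(=O)(=O)CCO
Why: Nucleophilic aromatic substitution of the second fluoride by an alkoxide that serves as a hydroxide surrogate; β-elimination of the vinyl sulfone releases the phenoxide in the same flask.

Step 15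
Reactants: 30 2-hydroxy-6-(4-iodo-2,6-dimethoxyphenoxy)-4-methoxybenzaldehyde; 31 tert-butyl bromoacetate
Product: 32 tert-butyl 2-[2-formyl-3-(4-iodo-2,6-dimethoxyphenoxy)-5-methoxyphenoxy]acetate
Conditions: K2CO3, DMF, rt
Reagents that add atoms: none
Why: Williamson alkylation at room temperature, below the temperature at which 2-formylaryloxyacetates condense to benzofurans. The tert-butyl ester is chosen so that the neighbouring phenol of 34 cannot close a lactone.

Step 16
Reactants: 32 tert-butyl 2-[2-formyl-3-(4-iodo-2,6-dimethoxyphenoxy)-5-methoxyphenoxy]acetate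
Product: 34 tert-butyl 2-[2-hydroxy-3-(4-iodo-2,6-dimethoxyphenoxy)-5-methoxyphenoxy]acetate, via aryl formate 33 (not isolated)
Conditions: mCPBA, CH2Cl2, 0 °C; Na2S2O3 wash; then K2CO3 (cat.), MeOH, 0 °C
Reagents that add atoms: 3-chloroperoxybenzoic acid, OOC(=O)c1cccc(Cl)c1
Why: Baeyer–Villiger oxidation; the 2,4,6-trioxygenated aryl group migrates readily, so the formyl carbon that activated steps 13 and 14 is exchanged for the ring B C1 oxygen. The reductive wash returns any iodide oxidised at iodine.

Step 17
Reactants: 34 tert-butyl 2-[2-hydroxy-3-(4-iodo-2,6-dimethoxyphenoxy)-5-methoxyphenoxy]acetate; 35 3,5-dimethoxyphenylboronic acid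
Product: 36 tert-butyl 2-[2-(3,5-dimethoxyphenoxy)-3-(4-iodo-2,6-dimethoxyphenoxy)-5-methoxyphenoxy]acetate
Conditions: 35 (2.5 equiv), Cu(OAc)2 (1.5 equiv), pyridine, 4 Å molecular sieves, CH2Cl2, dry air, rt
Reagents that add atoms: none
Why: Chan–Lam coupling; the oxidative copper-mediated arylation runs at room temperature, accepts 2,6-disubstituted phenols and leaves the aryl iodide alone. Ring A has no ortho substituent.

Step 18
Reactants: 36 tert-butyl 2-[2-(3,5-dimethoxyphenoxy)-3-(4-iodo-2,6-dimethoxyphenoxy)-5-methoxyphenoxy]acetate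
Product: 37 2-[2-(3,5-dimethoxyphenoxy)-3-(4-iodo-2,6-dimethoxyphenoxy)-5-methoxyphenoxy]acetic acid
Conditions: TFA, Et3SiH, CH2Cl2, 0 °C to rt
Reagents that add atoms: none
Why: Acidolysis of the tert-butyl ester; the silane reduces the tert-butyl cation before it can alkylate ring A.

Step 19
Reactants: 37 2-[2-(3,5-dimethoxyphenoxy)-3-(4-iodo-2,6-dimethoxyphenoxy)-5-methoxyphenoxy]acetic acid; 15 ethoxyethyne
Product: 40 4-[2-(3,5-dimethoxyphenoxy)-3-(4-iodo-2,6-dimethoxyphenoxy)-5-methoxyphenoxy]-3-ethoxycyclobut-2-en-1-one (racemic), via acid chloride 38 (not isolated), via aryloxyketene 39 (not isolated)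
Conditions: 1-chloro-N,N,2-trimethylprop-1-en-1-amine, CH2Cl2, 0 °C to rt; then 15 (4 equiv), Et3N (slow addition), Et2O, 0 °C to rt
Reagents that add atoms: none
Why: Same acid chloride formation, dehydrochlorination and ketene–alkoxyalkyne (2+2) cycloaddition as in step 8, on one arm. The neutral activation matters more here because ring A would be formylated by a Vilsmeier reagent.

Step 20
Reactants: 40 4-[2-(3,5-dimethoxyphenoxy)-3-(4-iodo-2,6-dimethoxyphenoxy)-5-methoxyphenoxy]-3-ethoxycyclobut-2-en-1-one; 6 2-(methoxyethynyl)-1,3,5-trimethoxybenzene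
Product: 44 6-[2-(3,5-dimethoxyphenoxy)-3-(4-iodo-2,6-dimethoxyphenoxy)-5-methoxyphenoxy]-5-ethoxy-3-methoxy-2-(2,4,6-trimethoxyphenyl)phenol, via vinylketene 41 (not isolated), via 4-vinylcyclobutenone 42 (not isolated), via dienylketene 43 (not isolated)
Conditions: 6 (2 equiv), degassed toluene, 110 °C, sealed vessel; then K2CO3, MeOH, rt
Reagents that add atoms: none
Why: Danheiser benzannulation as in step 9 on a single cyclobutenone (4π opening, ketene–ynol ether (2+2), 4π opening, 6π closure of ring E', tautomerisation), with the same polarity control of regiochemistry. The aryl iodide is inert to the metal-free thermal conditions.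

Step 21
Reactants: 44 6-[2-(3,5-dimethoxyphenoxy)-3-(4-iodo-2,6-dimethoxyphenoxy)-5-methoxyphenoxy]-5-ethoxy-3-methoxy-2-(2,4,6-trimethoxyphenyl)phenol
Product: 45 1-[6-ethoxy-2,4-dimethoxy-3-(2,4,6-trimethoxyphenyl)phenoxy]-2-(3,5-dimethoxyphenoxy)-3-(4-iodo-2,6-dimethoxyphenoxy)-5-methoxybenzene
Conditions: MeI, K2CO3, DMF, 50 °C
Reagents that add atoms: iodomethane, CI
Why: Williamson methylation of the new phenol; this leaves no free hydroxyl in the iodide.

Step 22
Reactants: 24 2,6-bis[6-ethoxy-2,4-dimethoxy-3-(2,4,6-trimethoxyphenyl)phenoxy]-4-methoxyphenol; 45 1-[6-ethoxy-2,4-dimethoxy-3-(2,4,6-trimethoxyphenyl)phenoxy]-2-(3,5-dimethoxyphenoxy)-3-(4-iodo-2,6-dimethoxyphenoxy)-5-methoxybenzene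
Product: 46 tetracosa-O-alkyl ether of 47 (all hydroxyls methylated except the C2 hydroxyl of each of the three rings E, which is ethylated)
Conditions: CuI (20 mol%), picolinic acid (40 mol%), K3PO4, DMSO, 100 °C, argon
Reagents that add atoms: none
Why: Ullmann-type diaryl ether synthesis; monovalent copper with picolinic acid couples 2,6-disubstituted phenols with aryl iodides. The crowding is all on the nucleophile, since the iodide carbon of ring C has two ortho hydrogens.

Step 23
Reactants: 46 tetracosa-O-alkyl ether of 47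
Product: 47 CNP0294555.0
Conditions: BBr3 (about 3 equiv per ether), CH2Cl2, −78 °C to rt, argon; then MeOH, H2O; Sephadex LH-20 under argon
Reagents that add atoms: none
Why: Lewis acid ether cleavage; bromide attacks the O-methyl and O-ethyl carbons of the boron-complexed ethers, and the O-aryl bonds of the six diaryl ethers are not cleaved. Hydrolysis of the aryl borates should give the 24 free hydroxyls.

## Compound list

1 | 1,3,5-trimethoxybenzene | COc1cc(OC)cc(OC)c1 | starting material
2 | 2-iodo-1,3,5-trimethoxybenzene | COc1cc(OC)c(I)c(OC)c1 | intermediate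
3 | 2-chloro-1,1-dimethoxyethane | COC(CCl)OC | starting material
4 | lithium methoxyacetylide | COC#C[Li] | intermediate
5 | (methoxyethynyl)zinc chloride | COC#C[Zn]Cl | intermediate
6 | 2-(methoxyethynyl)-1,3,5-trimethoxybenzene | COC#Cc1c(OC)cc(OC)cc1OC | intermediate
7 | 3,4,5-trihydroxybenzaldehyde | O=Cc1cc(O)c(O)c(O)c1 | starting material
8 | 4-(benzyloxy)-3,5-dihydroxybenzaldehyde | O=Cc1cc(O)c(OCc2ccccc2)c(O)c1 | intermediate
9 | methyl bromoacetate | COC(=O)CBr | starting material
10 | dimethyl 2,2'-{[2-(benzyloxy)-5-formyl-1,3-phenylene]bis(oxy)}diacetate | COC(=O)COc1cc(C=O)cc(OCC(=O)OC)c1OCc1ccccc1 | intermediate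
11 | dimethyl 2,2'-{[2-(benzyloxy)-5-(formyloxy)-1,3-phenylene]bis(oxy)}diacetate | COC(=O)COc1cc(OC=O)cc(OCC(=O)OC)c1OCc1ccccc1 | intermediate
12 | dimethyl 2,2'-{[2-(benzyloxy)-5-hydroxy-1,3-phenylene]bis(oxy)}diacetate | COC(=O)COc1cc(O)cc(OCC(=O)OC)c1OCc1ccccc1 | intermediate
13 | dimethyl 2,2'-{[2-(benzyloxy)-5-methoxy-1,3-phenylene]bis(oxy)}diacetate | COC(=O)COc1cc(OC)cc(OCC(=O)OC)c1OCc1ccccc1 | intermediate
14 | 2,2'-{[2-(benzyloxy)-5-methoxy-1,3-phenylene]bis(oxy)}diacetic acid | OC(=O)COc1cc(OC)cc(OCC(O)=O)c1OCc1ccccc1 | intermediate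
15 | ethoxyethyne | CCOC#C | starting material
16 | 2,2'-{[2-(benzyloxy)-5-methoxy-1,3-phenylene]bis(oxy)}diacetyl dichloride | ClC(=O)COc1cc(OC)cc(OCC(Cl)=O)c1OCc1ccccc1 | intermediate
17 | 2,2'-{[2-(benzyloxy)-5-methoxy-1,3-phenylene]bis(oxy)}bis(ethen-1-one) | O=C=COc1cc(OC)cc(OC=C=O)c1OCc1ccccc1 | intermediate
18 | 4,4'-{[2-(benzyloxy)-5-methoxy-1,3-phenylene]bis(oxy)}bis(3-ethoxycyclobut-2-en-1-one), mixture of diastereomers, configuration not assigned | CCOC1=CC(=O)C1Oc1cc(OC)cc(OC2C(=O)C=C2OCC)c1OCc1ccccc1 | intermediate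
19 | 4,4'-{[2-(benzyloxy)-5-methoxy-1,3-phenylene]bis(oxy)}bis(3-ethoxybuta-1,3-dien-1-one), both arms opened, alkene geometry not specified | CCOC(C=C=O)=COc1cc(OC)cc(OC=C(OCC)C=C=O)c1OCc1ccccc1 | intermediate
20 | bis(4-vinylcyclobutenone): each arm 4-[2-(aryloxy)-1-ethoxyethenyl]-3-methoxy-2-(2,4,6-trimethoxyphenyl)cyclobut-2-en-1-one on the ring D C2 and C6 oxygens | CCOC(=COc1cc(OC)cc(OC=C(OCC)C2C(=O)C(c3c(OC)cc(OC)cc3OC)=C2OC)c1OCc1ccccc1)C1C(=O)C(c2c(OC)cc(OC)cc2OC)=C1OC | intermediate
21 | bis(dienylketene): each arm 6-(aryloxy)-5-ethoxy-3-methoxy-2-(2,4,6-trimethoxyphenyl)hexa-1,3,5-trien-1-one on the ring D C2 and C6 oxygens | CCOC(C=C(OC)C(=C=O)c1c(OC)cc(OC)cc1OC)=COc1cc(OC)cc(OC=C(OCC)C=C(OC)C(=C=O)c2c(OC)cc(OC)cc2OC)c1OCc1ccccc1 | intermediate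
22 | 6,6'-{[2-(benzyloxy)-5-methoxy-1,3-phenylene]bis(oxy)}bis[5-ethoxy-3-methoxy-2-(2,4,6-trimethoxyphenyl)phenol] | CCOc1cc(OC)c(-c2c(OC)cc(OC)cc2OC)c(O)c1Oc1cc(OC)cc(Oc2c(OCC)cc(OC)c(-c3c(OC)cc(OC)cc3OC)c2O)c1OCc1ccccc1 | intermediate
23 | 2-(benzyloxy)-1,3-bis[6-ethoxy-2,4-dimethoxy-3-(2,4,6-trimethoxyphenyl)phenoxy]-5-methoxybenzene | CCOc1cc(OC)c(-c2c(OC)cc(OC)cc2OC)c(OC)c1Oc1cc(OC)cc(Oc2c(OCC)cc(OC)c(-c3c(OC)cc(OC)cc3OC)c2OC)c1OCc1ccccc1 | intermediate
24 | 2,6-bis[6-ethoxy-2,4-dimethoxy-3-(2,4,6-trimethoxyphenyl)phenoxy]-4-methoxyphenol | CCOc1cc(OC)c(-c2c(OC)cc(OC)cc2OC)c(OC)c1Oc1cc(OC)cc(Oc2c(OCC)cc(OC)c(-c3c(OC)cc(OC)cc3OC)c2OC)c1O | intermediate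
25 | 2,6-dimethoxyphenol | COc1cccc(OC)c1O | starting material
26 | 4-iodo-2,6-dimethoxyphenol | COc1cc(I)cc(OC)c1O | intermediate
27 | 2,6-difluoro-4-methoxybenzaldehyde | COc1cc(F)c(C=O)c(F)c1 | starting material
28 | 2-fluoro-6-(4-iodo-2,6-dimethoxyphenoxy)-4-methoxybenzaldehyde | COc1cc(F)c(C=O)c(Oc2c(OC)cc(I)cc2OC)c1 | intermediate
29 | 2-(4-iodo-2,6-dimethoxyphenoxy)-4-methoxy-6-[2-(methylsulfonyl)ethoxy]benzaldehyde | COc1cc(OCCS(C)(=O)=O)c(C=O)c(Oc2c(OC)cc(I)cc2OC)c1 | intermediate
30 | 2-hydroxy-6-(4-iodo-2,6-dimethoxyphenoxy)-4-methoxybenzaldehyde | COc1cc(O)c(C=O)c(Oc2c(OC)cc(I)cc2OC)c1 | intermediate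
31 | tert-butyl bromoacetate | CC(C)(C)OC(=O)CBr | starting material
32 | tert-butyl 2-[2-formyl-3-(4-iodo-2,6-dimethoxyphenoxy)-5-methoxyphenoxy]acetate | COc1cc(OCC(=O)OC(C)(C)C)c(C=O)c(Oc2c(OC)cc(I)cc2OC)c1 | intermediate
33 | tert-butyl 2-[2-(formyloxy)-3-(4-iodo-2,6-dimethoxyphenoxy)-5-methoxyphenoxy]acetate | COc1cc(OCC(=O)OC(C)(C)C)c(OC=O)c(Oc2c(OC)cc(I)cc2OC)c1 | intermediate
34 | tert-butyl 2-[2-hydroxy-3-(4-iodo-2,6-dimethoxyphenoxy)-5-methoxyphenoxy]acetate | COc1cc(OCC(=O)OC(C)(C)C)c(O)c(Oc2c(OC)cc(I)cc2OC)c1 | intermediate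
35 | 3,5-dimethoxyphenylboronic acid | COc1cc(OC)cc(B(O)O)c1 | starting material
36 | tert-butyl 2-[2-(3,5-dimethoxyphenoxy)-3-(4-iodo-2,6-dimethoxyphenoxy)-5-methoxyphenoxy]acetate | COc1cc(OC)cc(Oc2c(OCC(=O)OC(C)(C)C)cc(OC)cc2Oc2c(OC)cc(I)cc2OC)c1 | intermediate
37 | 2-[2-(3,5-dimethoxyphenoxy)-3-(4-iodo-2,6-dimethoxyphenoxy)-5-methoxyphenoxy]acetic acid | COc1cc(OC)cc(Oc2c(OCC(O)=O)cc(OC)cc2Oc2c(OC)cc(I)cc2OC)c1 | intermediate
38 | 2-[2-(3,5-dimethoxyphenoxy)-3-(4-iodo-2,6-dimethoxyphenoxy)-5-methoxyphenoxy]acetyl chloride | COc1cc(OC)cc(Oc2c(OCC(Cl)=O)cc(OC)cc2Oc2c(OC)cc(I)cc2OC)c1 | intermediate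
39 | 2-[2-(3,5-dimethoxyphenoxy)-3-(4-iodo-2,6-dimethoxyphenoxy)-5-methoxyphenoxy]ethen-1-one | COc1cc(OC)cc(Oc2c(OC=C=O)cc(OC)cc2Oc2c(OC)cc(I)cc2OC)c1 | intermediate
40 | 4-[2-(3,5-dimethoxyphenoxy)-3-(4-iodo-2,6-dimethoxyphenoxy)-5-methoxyphenoxy]-3-ethoxycyclobut-2-en-1-one, racemic | CCOC1=CC(=O)C1Oc1cc(OC)cc(Oc2c(OC)cc(I)cc2OC)c1Oc1cc(OC)cc(OC)c1 | intermediate
41 | 4-[2-(3,5-dimethoxyphenoxy)-3-(4-iodo-2,6-dimethoxyphenoxy)-5-methoxyphenoxy]-3-ethoxybuta-1,3-dien-1-one, alkene geometry not specified | CCOC(C=C=O)=COc1cc(OC)cc(Oc2c(OC)cc(I)cc2OC)c1Oc1cc(OC)cc(OC)c1 | intermediate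
42 | 4-{2-[2-(3,5-dimethoxyphenoxy)-3-(4-iodo-2,6-dimethoxyphenoxy)-5-methoxyphenoxy]-1-ethoxyethenyl}-3-methoxy-2-(2,4,6-trimethoxyphenyl)cyclobut-2-en-1-one | CCOC(=COc1cc(OC)cc(Oc2c(OC)cc(I)cc2OC)c1Oc1cc(OC)cc(OC)c1)C1C(=O)C(c2c(OC)cc(OC)cc2OC)=C1OC | intermediate
43 | 6-[2-(3,5-dimethoxyphenoxy)-3-(4-iodo-2,6-dimethoxyphenoxy)-5-methoxyphenoxy]-5-ethoxy-3-methoxy-2-(2,4,6-trimethoxyphenyl)hexa-1,3,5-trien-1-one | CCOC(C=C(OC)C(=C=O)c1c(OC)cc(OC)cc1OC)=COc1cc(OC)cc(Oc2c(OC)cc(I)cc2OC)c1Oc1cc(OC)cc(OC)c1 | intermediate
44 | 6-[2-(3,5-dimethoxyphenoxy)-3-(4-iodo-2,6-dimethoxyphenoxy)-5-methoxyphenoxy]-5-ethoxy-3-methoxy-2-(2,4,6-trimethoxyphenyl)phenol | CCOc1cc(OC)c(-c2c(OC)cc(OC)cc2OC)c(O)c1Oc1cc(OC)cc(Oc2c(OC)cc(I)cc2OC)c1Oc1cc(OC)cc(OC)c1 | intermediate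
45 | 1-[6-ethoxy-2,4-dimethoxy-3-(2,4,6-trimethoxyphenyl)phenoxy]-2-(3,5-dimethoxyphenoxy)-3-(4-iodo-2,6-dimethoxyphenoxy)-5-methoxybenzene | CCOc1cc(OC)c(-c2c(OC)cc(OC)cc2OC)c(OC)c1Oc1cc(OC)cc(Oc2c(OC)cc(I)cc2OC)c1Oc1cc(OC)cc(OC)c1 | intermediate
46 | tetracosa-O-alkyl ether of 47 (21 methyl ethers; ethyl ether on the C2 oxygen of each ring E) | CCOc1cc(OC)c(-c2c(OC)cc(OC)cc2OC)c(OC)c1Oc1cc(OC)cc(Oc2c(OC)cc(Oc3c(Oc4c(OCC)cc(OC)c(-c5c(OC)cc(OC)cc5OC)c4OC)cc(OC)cc3Oc3c(OCC)cc(OC)c(-c4c(OC)cc(OC)cc4OC)c3OC)cc2OC)c1Oc1cc(OC)cc(OC)c1 | intermediate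
47 | CNP0294555.0 | Oc1cc(O)cc(Oc2c(Oc3c(O)cc(Oc4c(Oc5c(O)cc(O)c(-c6c(O)cc(O)cc6O)c5O)cc(O)cc4Oc4c(O)cc(O)c(-c5c(O)cc(O)cc5O)c4O)cc3O)cc(O)cc2Oc2c(O)cc(O)c(-c3c(O)cc(O)cc3O)c2O)c1 | target

## Step count and least certain steps

Total: 23 steps. Longest linear sequence: 12 steps (25 through steps 12 to 23). The ring D line is 11 steps (7 through steps 3 to 11, then 22 and 23).

**Step 9 (key step).** What is most likely to go wrong is that the aryloxy-substituted vinylketene is consumed by dimerisation, or by acylating phenol already formed, faster than the hindered ynol ether traps it twice, so that mono-annulated and oligomeric material dominates. An aryloxy group is also a weaker donor than an alkoxy group, so the ring opening may need a temperature at which 6 degrades. Step 20 shares this risk. The fallback keeps one annulation on a simpler cyclobutenone and makes the ring D and ring B ethers by the substitution chemistry of step 13. It sets out from 15, 6 and 27 and comes back at 24 and, for the third arm, at 45. (Benzyloxy)acetyl chloride, Et3N and 15 would give 4-(benzyloxy)-3-ethoxycyclobut-2-en-1-one F1, whose alkoxy donor should lower the opening temperature. Heating F1 with 6 would give 2-(benzyloxy)-3-ethoxy-5-methoxy-6-(2,4,6-trimethoxyphenyl)phenol F2; methylation would give 2-(benzyloxy)-1-ethoxy-3,5-dimethoxy-4-(2,4,6-trimethoxyphenyl)benzene F3, and hydrogenolysis 6-ethoxy-2,4-dimethoxy-3-(2,4,6-trimethoxyphenyl)phenol F4. Two equivalents of F4 would displace both fluorides of 27 (Cs2CO3, DMSO, 120 °C) to give 2,6-bis[6-ethoxy-2,4-dimethoxy-3-(2,4,6-trimethoxyphenyl)phenoxy]-4-methoxybenzaldehyde F5. Baeyer–Villiger oxidation would give the aryl formate F6 and methanolysis 24. For the third arm, F4 and 28 would give 2-[6-ethoxy-2,4-dimethoxy-3-(2,4,6-trimethoxyphenyl)phenoxy]-6-(4-iodo-2,6-dimethoxyphenoxy)-4-methoxybenzaldehyde F7, then the aryl formate F8 and 2-[6-ethoxy-2,4-dimethoxy-3-(2,4,6-trimethoxyphenyl)phenoxy]-6-(4-iodo-2,6-dimethoxyphenoxy)-4-methoxyphenol F9, and the coupling of step 17 with 35 would give 45.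

**Step 8.** The two aryloxyketenes may oligomerise, or be intercepted by the amine, faster than the modestly nucleophilic alkoxyalkyne adds, and both arms must succeed. The fallback is the detour given for step 9: it sets out from 15 and 6, runs the same cycloaddition once on a cheap monofunctional acid chloride where a modest return costs little (F1), and comes back at 24 through F2 to F6, so that step 8 is not needed.

**Step 22.** C–O bond formation at a phenoxide shielded by two bulky aryloxy groups may be slower than reduction of the C–I bond of 45 or oxidative loss of the electron-rich phenol 24. The fallback changes metal and mechanism to a Buchwald–Hartwig etherification (Pd(OAc)2, 2-di-tert-butylphosphino-2',4',6'-triisopropylbiphenyl, K3PO4, toluene, 100 °C). Zerovalent palladium inserts into the unhindered C–I bond, and the C–O reductive elimination is accelerated by crowding, whereas crowding slows the copper reaction. It sets out from 24 and 45 and comes back at 46 without a new compound.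

**Step 23.** Cleavage of 24 ethers may stop short at the ethyl ethers and at methoxy groups buried between two substituents, and the free polyphenol may oxidise during the long reaction and on purification. The fallback sets out from 46 and comes back at 47. Dealkylation with AlBr3 and EtSH (thiol attack on the aluminium-complexed ether) is followed by acetylation of the crude product (Ac2O, pyridine) to the tetracosaacetate F11, which is stable in air and can be purified on silica gel and checked for completeness. K2CO3 in degassed MeOH then releases 47.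

**Step 17.** The electron-rich phenol 34 may be oxidised by Cu(OAc)2 and air, and the boronic acid may be lost to protodeboronation and homocoupling before the hindered phenol is arylated. The fallback sets out from 34 and 1 and comes back at 36. 1-Iodo-3,5-dimethoxybenzene is oxidised (mCPBA, TsOH, MeCN) and condensed with 1 to give (3,5-dimethoxyphenyl)(2,4,6-trimethoxyphenyl)iodonium tosylate F10, which arylates the phenoxide of 34 without metal or oxidant (K2CO3, MeCN, 50 °C). The less electron-rich aryl group is transferred.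

**Step 2.** The Negishi coupling may be slow at the doubly ortho-substituted iodide, and the electron-rich ynol ether may hydrate on work-up. The fallback sets out from 1 and comes back at 6. Friedel–Crafts acylation of 1 with methoxyacetyl chloride (SnCl4, CH2Cl2, −20 °C) gives 2-methoxy-1-(2,4,6-trimethoxyphenyl)ethanone F12. Enolisation and triflation (KHMDS, PhNTf2) give the enol triflate F13, and elimination with KOtBu gives 6 under basic conditions throughout.

## Further compounds

F1 | step 9 | 4-(benzyloxy)-3-ethoxycyclobut-2-en-1-one | CCOC1=CC(=O)C1OCc1ccccc1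
F2 | step 9 | 2-(benzyloxy)-3-ethoxy-5-methoxy-6-(2,4,6-trimethoxyphenyl)phenol | CCOc1cc(OC)c(-c2c(OC)cc(OC)cc2OC)c(O)c1OCc1ccccc1
F3 | step 9 | 2-(benzyloxy)-1-ethoxy-3,5-dimethoxy-4-(2,4,6-trimethoxyphenyl)benzene | CCOc1cc(OC)c(-c2c(OC)cc(OC)cc2OC)c(OC)c1OCc1ccccc1
F4 | step 9 | 6-ethoxy-2,4-dimethoxy-3-(2,4,6-trimethoxyphenyl)phenol | CCOc1cc(OC)c(-c2c(OC)cc(OC)cc2OC)c(OC)c1O
F5 | step 9 | 2,6-bis[6-ethoxy-2,4-dimethoxy-3-(2,4,6-trimethoxyphenyl)phenoxy]-4-methoxybenzaldehyde | COc1cc(Oc2c(OCC)cc(OC)c(-c3c(OC)cc(OC)cc3OC)c2OC)c(C=O)c(Oc2c(OCC)cc(OC)c(-c3c(OC)cc(OC)cc3OC)c2OC)c1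
F6 | step 9 | 2,6-bis[6-ethoxy-2,4-dimethoxy-3-(2,4,6-trimethoxyphenyl)phenoxy]-4-methoxyphenyl formate | COc1cc(Oc2c(OCC)cc(OC)c(-c3c(OC)cc(OC)cc3OC)c2OC)c(OC=O)c(Oc2c(OCC)cc(OC)c(-c3c(OC)cc(OC)cc3OC)c2OC)c1
F7 | step 9 | 2-[6-ethoxy-2,4-dimethoxy-3-(2,4,6-trimethoxyphenyl)phenoxy]-6-(4-iodo-2,6-dimethoxyphenoxy)-4-methoxybenzaldehyde | COc1cc(Oc2c(OCC)cc(OC)c(-c3c(OC)cc(OC)cc3OC)c2OC)c(C=O)c(Oc2c(OC)cc(I)cc2OC)c1
F8 | step 9 | 2-[6-ethoxy-2,4-dimethoxy-3-(2,4,6-trimethoxyphenyl)phenoxy]-6-(4-iodo-2,6-dimethoxyphenoxy)-4-methoxyphenyl formate | COc1cc(Oc2c(OCC)cc(OC)c(-c3c(OC)cc(OC)cc3OC)c2OC)c(OC=O)c(Oc2c(OC)cc(I)cc2OC)c1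
F9 | step 9 | 2-[6-ethoxy-2,4-dimethoxy-3-(2,4,6-trimethoxyphenyl)phenoxy]-6-(4-iodo-2,6-dimethoxyphenoxy)-4-methoxyphenol | COc1cc(Oc2c(OCC)cc(OC)c(-c3c(OC)cc(OC)cc3OC)c2OC)c(O)c(Oc2c(OC)cc(I)cc2OC)c1
F0 | step 8 | none | none
F0 | step 22 | none | none
F10 | step 17 | (3,5-dimethoxyphenyl)(2,4,6-trimethoxyphenyl)iodonium 4-methylbenzenesulfonate | COc1cc(OC)cc([I+]c2c(OC)cc(OC)cc2OC)c1.Cc1ccc(cc1)S([O-])(=O)=O
F11 | step 23 | tetracosaacetate of 47 | CC(=O)Oc1cc(OC(C)=O)cc(Oc2c(Oc3c(OC(C)=O)cc(Oc4c(Oc5c(OC(C)=O)cc(OC(C)=O)c(-c6c(OC(C)=O)cc(OC(C)=O)cc6OC(C)=O)c5OC(C)=O)cc(OC(C)=O)cc4Oc4c(OC(C)=O)cc(OC(C)=O)c(-c5c(OC(C)=O)cc(OC(C)=O)cc5OC(C)=O)c4OC(C)=O)cc3OC(C)=O)cc(OC(C)=O)cc2Oc2c(OC(C)=O)cc(OC(C)=O)c(-c3c(OC(C)=O)cc(OC(C)=O)cc3OC(C)=O)c2OC(C)=O)c1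
F12 | step 2 | 2-methoxy-1-(2,4,6-trimethoxyphenyl)ethanone | COCC(=O)c1c(OC)cc(OC)cc1OC
F13 | step 2 | 2-methoxy-1-(2,4,6-trimethoxyphenyl)ethenyl trifluoromethanesulfonate | COC=C(OS(=O)(=O)C(F)(F)F)c1c(OC)cc(OC)cc1OC
A1 | alternative 1 | 2,6-bis[(2,2',4,4',6,6'-hexamethoxybiphenyl-3-yl)oxy]-1,4-benzoquinone | O=C1C=C(Oc2c(OC)cc(OC)c(-c3c(OC)cc(OC)cc3OC)c2OC)C(=O)C(Oc2c(OC)cc(OC)c(-c3c(OC)cc(OC)cc3OC)c2OC)=C1
A2 | alternative 1 | 2,2',4,4',6,6'-hexamethoxybiphenyl-3-ol | COc1cc(OC)c(-c2c(OC)cc(OC)cc2OC)c(OC)c1O
A3 | alternative 1 | 2,6-dichloro-1,4-benzoquinone | O=C1C=C(Cl)C(=O)C(Cl)=C1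
A4 | alternative 2 | dimethyl 5-[3-(benzyloxy)-2,4,6-trimethoxyphenyl]-2,4,6-trihydroxyisophthalate | COC(=O)c1c(O)c(C(=O)OC)c(O)c(-c2c(OC)cc(OC)c(OCc3ccccc3)c2OC)c1O
A5 | alternative 2 | dimethyl 2-[3-(benzyloxy)-2,4,6-trimethoxyphenyl]malonate | COC(=O)C(C(=O)OC)c1c(OC)cc(OC)c(OCc2ccccc2)c1OC
A6 | alternative 2 | dimethyl 3-oxopentanedioate | COC(=O)CC(=O)CC(=O)OC
A7 | alternative 3 | methylated A–B–C–E–F pentameric ether with a benzyl ether on ring C C4 | COc1cc(OC)cc(Oc2c(Oc3c(OC)cc(OCc4ccccc4)cc3OC)cc(OC)cc2Oc2c(OC)cc(OC)c(-c3c(OC)cc(OC)cc3OC)c2OC)c1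
A8 | alternative 3 | 6-aryloxy-4-methoxy-2H-pyran-2-one carrying the ring B oxygen at C6 | COC1=CC(=O)OC(Oc2c(Oc3c(OC)cc(OCc4ccccc4)cc3OC)cc(OC)cc2Oc2c(OC)cc(OC)c(-c3c(OC)cc(OC)cc3OC)c2OC)=C1
A9 | alternative 3 | 1,1-dimethoxyethene | COC(=C)OC
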